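**Retrosynthetic overview** (flavan numbering of the target is used for all ring atoms: O1, C2–C4, C4a, C5–C8, C8a)

1. Pongaflavanol ⇒ its C4 ketone, a dearomatized 5‑methoxy‑8,8‑diprenylflavanone, by cis‑selective 1,2‑reduction (C4 is set from C2).
2. That flavanone ⇒ benzaldehyde + a ring A dienone with a 1‑silyloxyvinyl group on C4a and a methoxy leaving group on C8a: catalytic asymmetric Mukaiyama aldol (C2–C3, sets C2), then ring C is closed by the O1–C8a bond with loss of methanol (formal hetero‑Diels–Alder).
3. Ring A dienone ⇒ 4‑hydroxy‑2,6‑dimethoxyacetophenone: bromine blocks the future C6, the two prenyl groups are placed on C8 one after the other (ortho C‑prenylation, then alkylative dearomatization), then the bromine is removed.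
4. Enabling feature: C8a is at once the β‑carbon of the C4 carbonyl (O1–C8a=C4a–C4=O is a dihydropyranone) and the δ‑carbon of the ring A dienone C7(=O)–C6=C5–C4a=C8a, which the quaternary C8 keeps from aromatizing. A methoxy group on C8a is therefore a doubly vinylogous ester leaving group, and ring A with an acetyl group on C4a is a built‑in Danishefsky‑type diene.
5. Ring order: ring B is bought (benzaldehyde), ring A is made first (dearomatized arene), ring C is closed in the key step.

Key step: step 6

Remark: compound 1, 1-(4-hydroxy-2,6-dimethoxyphenyl)ethan-1-one, is assumed to be a purchasable catalogue compound.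

**Step 1**
Reactants: 1 1-(4-hydroxy-2,6-dimethoxyphenyl)ethan-1-one
Product: 2 1-(3-bromo-4-hydroxy-2,6-dimethoxyphenyl)ethan-1-one
Conditions: NBS (1.0 equiv), MeCN, 0 °C, dark
Reagents that add atoms: N-bromosuccinimide, O=C1CCC(=O)N1Br
Why: Electrophilic aromatic bromination goes ortho to the free phenol (the two ortho positions are equivalent, the para position carries the acetyl group), and one equivalent should stop at the monobromide, whose bromine blocks the future C6 in steps 2 and 3.

**Step 2**
Reactants: 2 1-(3-bromo-4-hydroxy-2,6-dimethoxyphenyl)ethan-1-one; 3 1-bromo-3-methylbut-2-ene (prenyl bromide)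
Product: 4 1-[3-bromo-4-hydroxy-2,6-dimethoxy-5-(3-methylbut-2-en-1-yl)phenyl]ethan-1-one
Conditions: NaH (1.05 equiv), toluene, 0 °C, then 3 (1.1 equiv), rt; aq NH4Cl work-up
Reagents that add atoms: none
Why: Ortho C‑alkylation of a sodium phenoxide held as a tight ion pair in a non‑polar medium should put the prenyl group on the only hydrogen‑bearing ortho carbon (the future C8), the para carbon being acylated and the other ortho carbon brominated, and tautomerization then restores the phenol; no stereocenter is formed.

**Step 3**
Reactants: 4 1-[3-bromo-4-hydroxy-2,6-dimethoxy-5-(3-methylbut-2-en-1-yl)phenyl]ethan-1-one; 3 1-bromo-3-methylbut-2-ene (prenyl bromide)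
Product: 5 4-acetyl-2-bromo-3,5-dimethoxy-6,6-bis(3-methylbut-2-en-1-yl)cyclohexa-2,4-dien-1-one
Conditions: NaH (1.1 equiv), toluene, 0 °C, then 3 (1.5 equiv), rt to 40 °C
Reagents that add atoms: none
Why: With both ortho carbons and the para carbon substituted, the phenoxide of 4 can be C‑alkylated only with loss of aromaticity (alkylative dearomatization), and the prenyl‑bearing ortho carbon should react in preference to the less nucleophilic, more hindered bromine‑bearing one, giving a gem‑diprenyl dienone that is stabilized as a 3,5‑dimethoxy vinylogous ester.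

**Step 4**
Reactants: 5 4-acetyl-2-bromo-3,5-dimethoxy-6,6-bis(3-methylbut-2-en-1-yl)cyclohexa-2,4-dien-1-one
Product: 6 4-acetyl-3,5-dimethoxy-6,6-bis(3-methylbut-2-en-1-yl)cyclohexa-2,4-dien-1-one
Conditions: Pd(OAc)2 (5 mol%), PPh3 (10 mol%), HCO2H (3 equiv), Et3N (4 equiv), DMF, 50 °C
Reagents that add atoms: none
Why: Zerovalent palladium should insert into the activated C6–Br bond of the α‑bromo enone and formate should deliver hydride (palladium‑catalysed reductive dehalogenation) faster than the vinylpalladium species can insert a trisubstituted prenyl alkene; no stereocenter is involved.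

**Step 5**
Reactants: 6 4-acetyl-3,5-dimethoxy-6,6-bis(3-methylbut-2-en-1-yl)cyclohexa-2,4-dien-1-one
Product: 7 3,5-dimethoxy-6,6-bis(3-methylbut-2-en-1-yl)-4-{1-[(trimethylsilyl)oxy]ethenyl}cyclohexa-2,4-dien-1-one
Conditions: TMSOTf (1.2 equiv), Et3N (1.5 equiv), CH2Cl2, 0 °C; pentane extraction, used crude
Reagents that add atoms: trimethylsilyl trifluoromethanesulfonate, C[Si](C)(C)OS(=O)(=O)C(F)(F)F
Why: Soft enolization and O‑silylation of the methyl ketone, the only enolizable carbonyl (C7=O lies between the quaternary C8 and the vinylic C6), should give the 2‑silyloxy diene just as Danishefsky's diene is made from 4‑methoxybut‑3‑en‑2‑one.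

**Step 6**
Reactants: 7 3,5-dimethoxy-6,6-bis(3-methylbut-2-en-1-yl)-4-{1-[(trimethylsilyl)oxy]ethenyl}cyclohexa-2,4-dien-1-one; 8 benzaldehyde
Product: 10 (2S)-5-methoxy-8,8-bis(3-methylbut-2-en-1-yl)-2-phenyl-2,3-dihydro-4H-chromene-4,7(8H)-dione, via aldol silyl ether 9 (not isolated)
Conditions: (S)-BINOL (20 mol%), Ti(OiPr)4 (10 mol%), 4 Å MS, Et2O, −20 °C, 8 (1.2 equiv); then TFA (2 equiv), wet CH2Cl2, 0 °C; aq NaHCO3 quench
Reagents that add atoms: none
Why: The silyl enol ether terminus C3 adds to the titanium‑bound aldehyde (Mukaiyama aldol), the developing cation being the vinylogous oxocarbenium centred on C8a, and silyl transfer gives aldol silyl ether 9; on acidification the C2 oxygen gives up its silyl group to the medium, adds to C8a and methanol is expelled (vinylogous transesterification), which closes ring C through the O1–C8a bond in a 6‑endo‑trig addition–elimination. The closest known reaction type is the BINOL–titanium‑catalysed Mukaiyama aldol/cyclocondensation of 1‑methoxy‑3‑silyloxy dienes with aldehydes (formal hetero‑Diels–Alder with a Danishefsky‑type diene). The new stereocenter C2 is set by the chiral titanium complex (catalyst control); (S)-BINOL is expected to direct attack to the Si face of benzaldehyde and give 2S, and the antipodal ligand would be used if the sense proves opposite. The step needs regioselection between C8a and C5, since both carry a methoxy group on a vinylogous ester carbon within six‑ring reach of O1. C8a is the β‑carbon of the new C4 ketone as well as the δ‑carbon of the C7 dienone and its methoxy group is twisted out of conjugation between C8 and C4a, whereas C5 is activated by C7=O alone; because the closure is reversible in acid, the isomer that would keep a methoxy group on C8a should also be the less stable one. The gem‑diprenyl carbon C8 rules out aromatization, so the dienone survives the acid.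

**Step 7**
Reactants: 10 (2S)-5-methoxy-8,8-bis(3-methylbut-2-en-1-yl)-2-phenyl-2,3-dihydro-4H-chromene-4,7(8H)-dione
Product: 11 (2S,4S)-4-hydroxy-5-methoxy-8,8-bis(3-methylbut-2-en-1-yl)-2-phenyl-3,4-dihydro-2H-chromen-7(8H)-one (pongaflavanol)
Conditions: NaBH4 (1.1 equiv), CeCl3·7H2O (1.1 equiv), MeOH, −78 °C; NaHCO3 quench, neutral work-up
Reagents that add atoms: none
Why: Luche 1,2‑reduction should take the C4 carbonyl (next to the C3 methylene) in preference to the C7 carbonyl (doubly vinylogous and neopentyl), and axial hydride attack on the half‑chair with equatorial phenyl should give the equatorial 2,4‑cis alcohol (4S), as in reductions of flavanones and 2‑substituted dihydropyranones.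

**Compound list**

1 | 1-(4-hydroxy-2,6-dimethoxyphenyl)ethan-1-one | CC(=O)c1c(OC)cc(O)cc1OC | starting material
2 | 1-(3-bromo-4-hydroxy-2,6-dimethoxyphenyl)ethan-1-one | CC(=O)c1c(OC)cc(O)c(Br)c1OC | intermediate
3 | 1-bromo-3-methylbut-2-ene (prenyl bromide) | CC(C)=CCBr | starting material
4 | 1-[3-bromo-4-hydroxy-2,6-dimethoxy-5-(3-methylbut-2-en-1-yl)phenyl]ethan-1-one | CC(=O)c1c(OC)c(CC=C(C)C)c(O)c(Br)c1OC | intermediate
5 | 4-acetyl-2-bromo-3,5-dimethoxy-6,6-bis(3-methylbut-2-en-1-yl)cyclohexa-2,4-dien-1-one | CC(=O)C1=C(OC)C(CC=C(C)C)(CC=C(C)C)C(=O)C(Br)=C1OC | intermediate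
6 | 4-acetyl-3,5-dimethoxy-6,6-bis(3-methylbut-2-en-1-yl)cyclohexa-2,4-dien-1-one | CC(=O)C1=C(OC)C(CC=C(C)C)(CC=C(C)C)C(=O)C=C1OC | intermediate
7 | 3,5-dimethoxy-6,6-bis(3-methylbut-2-en-1-yl)-4-{1-[(trimethylsilyl)oxy]ethenyl}cyclohexa-2,4-dien-1-one | C=C(O[Si](C)(C)C)C1=C(OC)C(CC=C(C)C)(CC=C(C)C)C(=O)C=C1OC | intermediate
8 | benzaldehyde | O=Cc1ccccc1 | starting material
9 | 3,5-dimethoxy-6,6-bis(3-methylbut-2-en-1-yl)-4-[(3S)-3-phenyl-3-(trimethylsilyloxy)propanoyl]cyclohexa-2,4-dien-1-one | C[Si](C)(C)O[C@@H](CC(=O)C1=C(OC)C(CC=C(C)C)(CC=C(C)C)C(=O)C=C1OC)c1ccccc1 | intermediate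
10 | (2S)-5-methoxy-8,8-bis(3-methylbut-2-en-1-yl)-2-phenyl-2,3-dihydro-4H-chromene-4,7(8H)-dione | COC1=CC(=O)C(CC=C(C)C)(CC=C(C)C)C2=C1C(=O)C[C@@H](c1ccccc1)O2 | intermediate
11 | (2S,4S)-4-hydroxy-5-methoxy-8,8-bis(3-methylbut-2-en-1-yl)-2-phenyl-3,4-dihydro-2H-chromen-7(8H)-one (pongaflavanol) | COC1=CC(=O)C(CC=C(C)C)(CC=C(C)C)C2=C1[C@@H](O)C[C@@H](c1ccccc1)O2 | target

**Totals**

Total step count: 7. Longest linear sequence: 7 steps (1 to 11).

**Steps most likely to fail**

Step 6 (key step). What may go wrong: the basic dienone carbonyl of 7 may bind the titanium catalyst, costing turnover and enantiofacial control; the ring closure may stray to the methoxy‑bearing C5; a prenyl group may cyclize onto a carbonyl oxygen under acid. The fallback sets out from compound 6 and comes back at compound 10. Compound 6 is converted with B‑chlorodiisopinocampheylborane (the enantiomer that directs attack to the Si face of the aldehyde) and Et3N in Et2O at −78 °C into its boron enolate and added to benzaldehyde 8. Oxidative work‑up (H2O2, pH 7 buffer) should give the free aldol 4-[(3S)-3-hydroxy-3-phenylpropanoyl]-3,5-dimethoxy-6,6-bis(3-methylbut-2-en-1-yl)cyclohexa-2,4-dien-1-one F1. This replaces catalytic Lewis‑acid control by stoichiometric reagent control and separates the two events. F1 is then closed in its own step under mild, equilibrating acid (camphorsulfonic acid cat., CH2Cl2 with a few equivalents of MeOH, 0 °C), so that an ether formed through C5 can revert and funnel to 10.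

Step 3. What may go wrong: O‑prenylation may win over the dearomatizing C‑alkylation, or the bromine‑bearing ortho carbon may be attacked. The fallback sets out from compound 1 and comes back at compound 6, so that steps 1 to 4 are replaced. Compound 1 is treated with NaH (2.2 equiv) and (Z)-1,4-dichlorobut-2-ene in toluene. After the first ortho C‑alkylation the second alkylation is intramolecular and can only reach the same ring carbon, which should give the spirodienone 9-acetyl-8,10-dimethoxyspiro[4.5]deca-2,7,9-trien-6-one F2 without any blocking group. Lemieux–Johnson cleavage of the isolated cyclopentene alkene (OsO4 cat., NaIO4, 2,6‑lutidine, dioxane–water) should give the dialdehyde 2,2'-(3-acetyl-2,4-dimethoxy-6-oxocyclohexa-2,4-diene-1,1-diyl)diacetaldehyde F3. A double Wittig reaction with isopropylidenetriphenylphosphorane (from isopropyltriphenylphosphonium iodide and n‑BuLi, THF, −78 °C) should then build both prenyl groups and give 6.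

Step 7. What may go wrong: hydride may attack the C7 carbonyl or add in 1,4 fashion, the cis preference may erode, or the allylic C4 alcohol may ionize in the Lewis‑acidic methanolic medium. The fallback sets out from compound 10 and comes back at compound 11. It replaces the chemical reductant by an enzyme: an NADPH‑dependent ketoreductase (alcohol dehydrogenase class), chosen from a panel for S‑selective reduction of the unhindered C4 ketone, in pH 7 buffer with a cosolvent and glucose/glucose dehydrogenase cofactor recycling. The enzyme should tell the C4 ketone from the neopentyl C7 ketone and set C4 by catalyst control at neutral pH; this fallback makes no compound outside the list (F0).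

**Further compounds**

F1 | step 6 | 4-[(3S)-3-hydroxy-3-phenylpropanoyl]-3,5-dimethoxy-6,6-bis(3-methylbut-2-en-1-yl)cyclohexa-2,4-dien-1-one | O[C@@H](CC(=O)C1=C(OC)C(CC=C(C)C)(CC=C(C)C)C(=O)C=C1OC)c1ccccc1
F2 | step 3 | 9-acetyl-8,10-dimethoxyspiro[4.5]deca-2,7,9-trien-6-one | CC(=O)C1=C(OC)C2(CC=CC2)C(=O)C=C1OC
F3 | step 3 | 2,2'-(3-acetyl-2,4-dimethoxy-6-oxocyclohexa-2,4-diene-1,1-diyl)diacetaldehyde | CC(=O)C1=C(OC)C(CC=O)(CC=O)C(=O)C=C1OC
F0 | step 7 | none | none
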